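**Structural features**

The target is an isoflavan quinone in which benzene ring A (C4a to C8a, methoxy groups at C6 and C7) is fused to the dihydropyran ring C (O1, C2, C3, C4), and C3 carries ring B through the C3–C1′ bond. Ring B is a 2,3-dimethoxy-1,4-benzoquinone with its carbonyl groups at C2′ and C5′ and its methoxy groups at C3′ and C4′. C3 is the only stereocentre, (S) with the priority order C2, C1′, C4, H, and it lies between two methylene groups with no neighbouring stereocentre or heteroatom to direct its formation. The quinone is the fragile group, being electrophilic, reducible and base-sensitive, and the adjacent C3–H can be lost through quinone-methide tautomerism, so ring B has to stay at the arene level until the last step. Ring A is a 1,2,4-trioxygenated benzene in which O1 and the C6 methoxy group are para, a hydroquinone diether about as easy to oxidise as a tetramethoxyphenyl ring, so a closing (NH4)2Ce(NO3)6 oxidation of a fully methylated ring B could not be trusted to spare ring A. For that reason O2′ is carried as a methoxymethyl ether from the start, so that the final oxidation acts on a free 2′-phenol para to the C5′ methoxy group while ring A has no free hydroxyl. The real difficulty is the enantioselective creation of C3, and the key step exploits the fact that ring C is the phenol oxygen O1 and the ortho carbon C4a of 3,4-dimethoxyphenol bridged by C2–C3–C4, a unit that maps onto a 2-arylacrolein (C2 the formyl carbon, C3 the α-carbon bearing ring B, C4 the methylene terminus).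

**Logic of the disconnections**

14 ⇒ 13. No skeletal bond is cut; the C2′ and C5′ carbonyl groups go back to a C2′ hydroxyl para to a C5′ methoxy group. Ring A has no free phenol, so a phenol-selective oxidant meets ring B alone, and the sensitive quinone exists only in the final compound. The forward step must deliver oxygen to the para carbon and leave C3–H untouched.

13 ⇒ 12. The O2′–H bond is exchanged for O2′–CH2OMe. The acetal keeps O2′ inert through the organometallic, hydride and Mitsunobu steps and earlier directs the metalation. Its removal must not touch the five aryl methyl ethers or the chroman.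

12 ⇒ 11. The O1–C2 bond is cut. This opens ring C to a phenol and a primary alcohol on an acyclic chain whose only stereocentre is C3. The forward closure must be an SN2 etherification at C2 that does not involve C3.

11 ⇒ 10. C2 is raised from the alcohol to the aldehyde level and O1–C2 is re-formed as a lactol. This brings the intermediate to the oxidation state that an aldehyde-based annulation delivers. The forward reduction must be faster than enolisation of the α-aryl aldehyde form.

10 ⇒ 7 + 8 (through 9). The C4–C4a and O1–C2 bonds are cut and the C3–H bond is removed, splitting the molecule into two achiral halves of similar size. The forward step must choose C- over O-alkylation, the less hindered ortho carbon of 8, and one face of C3 in the protonation.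

7 ⇒ 6. The C2 formyl group is masked as a diethyl acetal. The acetal can be stored and survives organometallic chemistry. The forward hydrolysis must leave the methoxymethyl ether intact and must not let the acrolein oligomerise.

6 ⇒ 2 + 3 (through 4 and 5). The C1′–C3 bond is cut, giving an arene with a free position ortho to its acetal oxygen and a three-carbon vinyl bromide. The forward step needs regioselective metalation next to the methoxymethoxy group and a cross-coupling that tolerates the allylic acetal.

2 ⇒ 1. The O–CH2OMe bond is cut, leading back to a purchasable phenol. The forward step is a simple O-alkylation.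

**Other disconnections considered**

Alternative 1: Conjunctive coupling around a vinylboronate.
- **Cut:** C3–C1′ and C4–C4a, on either side of a two-carbon vinyl unit.
- **Forward step:** Aryllithium A1 adds to the boron of pinacol vinylboronate A2. An arylpalladium species from triflate A3, generated with Pd(OAc)2 and a chiral bisphosphine, then triggers a 1,2-shift of the ring B aryl group from boron to C3 while C4–C4a forms by reductive elimination, giving boronate A4.
- **In its favour:** The reaction class is established for aryl triflates and aryl migrating groups, the stereocentre is set catalytically, and the three fragments are simple. On precedent for the stereodefining event it is the better of the two plans, and it equals the chosen plan in making two skeletal bonds and one stereocentre in one step.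
- **Against it here:** Boron ends up on C3, where the target needs the C2 methylene. A4 therefore needs a Matteson one-carbon homologation, C–B oxidation, debenzylation and Mitsunobu closure, and ring C is not formed in the key step. Both aryl partners are ortho-substituted and electron-rich, which should slow migration and oxidative addition. The ring B end-game problem is unchanged, because A4 carries a fully methylated ring B.
- **Comparison:** Mechanistically safer, but about three steps longer than the chosen route and with a less secure last oxidation.

Alternative 2: Chromene–quinone annulation, then hydrogenolysis.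
- **Cut:** C3–C1′, plus a temporary C4–O bond to a ring B oxygen.
- **Forward step:** A chiral tetravalent titanium Lewis acid (TiCl4/Ti(OiPr)4 with a chiral diol ligand) activates quinone A6. C3 of chromene A5 attacks its unsubstituted carbon and the neighbouring quinone oxygen traps the C4 benzylic cation, giving cis-pterocarpan A7. Hydrogenolysis of the benzylic C4–O bond (H2, Pd/C) gives hydroquinone A8, which mild oxidants (air, Ag2O) should take to 14.
- **In its favour:** It is the better plan on step count (three steps from A5 and A6). Ring B arrives with its final oxygenation, and the closing hydroquinone oxidation is at least the equal of the phenol oxidation chosen here, since it cannot touch ring A. The annulation type is known for 2-alkoxyquinones and 2H-chromenes.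
- **Against it here:** The reaction class typically needs the chiral titanium complex in stoichiometric amount or more. A6 has two equivalent chelating sites and two donor methoxy groups, so it should be less reactive and less well organised than a mono-alkoxyquinone. Cyclobutane and bicyclic by-products compete, and electron-rich A5 is acid-sensitive.
- **Comparison:** Shorter and with a cleaner end-game, but the stereocentre depends on a stoichiometric chiral metal reagent. The chosen plan is catalytic in chiral material and forms ring C directly, at the price of an untested key step.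

Alternative 3: [2+2+2] cyclotrimerisation building rings A and C together.
- **Cut:** C4a–C8a, C5–C6 and C7–C8, so ring A is made from three alkynes.
- **Forward step:** Diyne A9 (tethered through C4–C3–C2–O1) and alkyne A10 cyclotrimerise under CpCo(CO)2 or RhCl(PPh3)3 to give A11.
- **In its favour:** It closes two rings in one step, which is better than the single ring closed by the chosen key step. The symmetrical alkyne removes any regiochemical question and places boron exactly at C6 and C7.
- **Against it here:** The step creates no stereocentre, so C3 must be set earlier in A9 by a separate asymmetric step. A9 contains a terminal ethynyl ether, which is hard to make and easily hydrated. After the key step, two C–B oxidations and two O-methylations of an air-sensitive intermediate only rebuild the ring that the chosen plan buys as 8. The ring B oxidation problem remains.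
- **Comparison:** Elegant in ring construction but clearly worse in step count, and it leaves the main difficulty, C3, unsolved.

Key step: step 4

Remark: compounds 1, 3 and 8 are taken as purchasable; 1 is otherwise one Dakin oxidation away from 2,3,4-trimethoxybenzaldehyde.

Remark: which enantiomer of the step 4 catalyst gives (3S) cannot be derived with certainty on paper, so the route is written for whichever hand of the tert-leucine-derived diamine furnishes that sense in the first correlation.

**Step 1**
Reactants: 1 2,3,4-trimethoxyphenol
Product: 2 1-(methoxymethoxy)-2,3,4-trimethoxybenzene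
Conditions: NaH, MOMCl, DMF, 0 °C to rt
Reagents that add atoms: chloromethyl methyl ether, COCCl
Why: Williamson-type O-alkylation of the phenoxide; the methoxymethyl ether is chosen because it directs ortho-lithiation, survives steps 2 to 6 and later comes off with mild acid.

**Step 2**
Reactants: 2 1-(methoxymethoxy)-2,3,4-trimethoxybenzene; 3 2-bromo-3,3-diethoxyprop-1-ene
Product: 6 1-(3,3-diethoxyprop-1-en-2-yl)-2-(methoxymethoxy)-3,4,5-trimethoxybenzene, via aryllithium 4 (not isolated), via arylzinc chloride 5 (not isolated)
Conditions: n-BuLi, THF, 0 °C; ZnCl2, 0 °C to rt; 3, Pd(PPh3)4 (5 mol%), THF, 50 °C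
Reagents that add atoms: none
Why: Directed ortho-metalation beside the chelating methoxymethoxy group (a stronger director than methoxy), transmetalation to zinc and Negishi coupling with the 1,1-disubstituted vinyl bromide; the acetal masks the aldehyde from the organometallics.

**Step 3**
Reactants: 6 1-(3,3-diethoxyprop-1-en-2-yl)-2-(methoxymethoxy)-3,4,5-trimethoxybenzene
Product: 7 2-[2-(methoxymethoxy)-3,4,5-trimethoxyphenyl]prop-2-enal
Conditions: oxalic acid (5% aq), THF, 0 °C to rt; used at once
Reagents that add atoms: water, O
Why: Acid-catalysed acetal hydrolysis; the diethyl acetal ionises through an alkoxyallyl cation far more readily than the formaldehyde-derived methoxymethyl ether, so weak aqueous acid should unmask only the aldehyde.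

**Step 4**
Reactants: 7 2-[2-(methoxymethoxy)-3,4,5-trimethoxyphenyl]prop-2-enal; 8 3,4-dimethoxyphenol
Product: 10 (3S)-6,7-dimethoxy-3-[2-(methoxymethoxy)-3,4,5-trimethoxyphenyl]chroman-2-ol (mixture of C2 anomers), via hydroxy aldehyde 9 (not isolated)
Conditions: N1,N1-diethyl-3,3-dimethylbutane-1,2-diamine·CF3SO3H (20 mol%, the enantiomer that leads to the 3S series), 7 added slowly to 8 (1.2 equiv), CHCl3, 0 °C
Reagents that add atoms: none
Why: Proposed new method: the primary amine of the catalyst condenses with 7 to an iminium ion, and the carbon of 8 that is ortho to OH and para to the 3-methoxy group attacks its methylene terminus (Friedel–Crafts-type conjugate addition, C4–C4a); the other ortho carbon lies between two oxygens and is shielded. Rearomatisation leaves an α-aryl enamine, and the neighbouring trialkylammonium N–H of the catalyst should hand its proton to one face of C3, which is the element that sets the only stereocentre. Hydrolysis releases hydroxy aldehyde 9, whose phenol oxygen adds to the carbonyl carbon in a 6-exo-trig closure (O1–C2) to lactol 10, taking the labile α-aryl aldehyde out of reach of renewed enamine formation. The closest known reaction types are the amine-catalysed Friedel–Crafts/hemiacetalisation of electron-rich phenols with β-substituted enals to chroman-2-ols and the primary–tertiary diamine-catalysed additions of indoles and thiols to α-substituted acroleins with enantioselective enamine protonation; the two have not been combined on an α-aryl acrolein. The step needs C- over O-alkylation (the oxa-Michael adduct is reversible while the C-adduct is drained by rearomatisation and lactol formation), ortho regioselectivity (secured by the substitution of 8) and facial selectivity in the protonation (secured by the catalyst; the ortho methoxymethoxy group twists ring B out of the enamine plane, which should keep the enamine basic enough for intramolecular proton transfer to outrun background protonation by the phenol).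

**Step 5**
Reactants: 10 (3S)-6,7-dimethoxy-3-[2-(methoxymethoxy)-3,4,5-trimethoxyphenyl]chroman-2-ol
Product: 11 (2S)-3-(2-hydroxy-4,5-dimethoxyphenyl)-2-[2-(methoxymethoxy)-3,4,5-trimethoxyphenyl]propan-1-ol
Conditions: NaBH4, EtOH, −20 to 0 °C; aq NH4Cl
Reagents that add atoms: none
Why: Borohydride reduction of a lactol, which reacts through the small equilibrium share of its ring-opened carbonyl tautomer (the same species as 9 in step 4); hydride addition to that aldehyde is fast at low temperature relative to enolisation, so C3 should keep its configuration.

**Step 6**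
Reactants: 11 (2S)-3-(2-hydroxy-4,5-dimethoxyphenyl)-2-[2-(methoxymethoxy)-3,4,5-trimethoxyphenyl]propan-1-ol
Product: 12 (3S)-6,7-dimethoxy-3-[2-(methoxymethoxy)-3,4,5-trimethoxyphenyl]chroman
Conditions: PPh3, DIAD, THF, 0 °C to rt
Reagents that add atoms: none
Why: Intramolecular Mitsunobu etherification; the ring A phenol displaces the activated primary alcohol (6-exo-tet at C2), C3 is not involved, and the only other phenolic oxygen is blocked as its acetal.

**Step 7**
Reactants: 12 (3S)-6,7-dimethoxy-3-[2-(methoxymethoxy)-3,4,5-trimethoxyphenyl]chroman
Product: 13 6-[(3S)-6,7-dimethoxychroman-3-yl]-2,3,4-trimethoxyphenol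
Conditions: HCl (cat., from AcCl), MeOH, 40 °C
Reagents that add atoms: none
Why: Acid-catalysed acetal exchange transfers the methoxymethyl group to methanol; aryl methyl ethers, the chroman ether and the non-acidic C3–H are inert to these conditions.

**Step 8**
Reactants: 13 6-[(3S)-6,7-dimethoxychroman-3-yl]-2,3,4-trimethoxyphenol
Product: 14 5-[(3S)-6,7-dimethoxy-3,4-dihydro-2H-chromen-3-yl]-2,3-dimethoxycyclohexa-2,5-diene-1,4-dione
Conditions: PhI(OAc)2 (1.1 equiv), MeCN/H2O 2:1, 0 °C
Reagents that add atoms: water, O
Why: Oxidative demethylation of a para-methoxyphenol by a trivalent iodine reagent: the phenol binds to iodine, water attacks the para carbon C5′ and the hemiketal loses methanol to give the 1,4-quinone; ring A has no free phenol and should not be engaged, and C3 is untouched.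

**Compound list**

1 | 2,3,4-trimethoxyphenol | COc1ccc(O)c(OC)c1OC | starting material
2 | 1-(methoxymethoxy)-2,3,4-trimethoxybenzene | COCOc1ccc(OC)c(OC)c1OC | intermediate
3 | 2-bromo-3,3-diethoxyprop-1-ene | C=C(Br)C(OCC)OCC | starting material
4 | [2-(methoxymethoxy)-3,4,5-trimethoxyphenyl]lithium (not isolated) | COCOc1c([Li])cc(OC)c(OC)c1OC | intermediate
5 | chloro[2-(methoxymethoxy)-3,4,5-trimethoxyphenyl]zinc (not isolated) | COCOc1c([Zn]Cl)cc(OC)c(OC)c1OC | intermediate
6 | 1-(3,3-diethoxyprop-1-en-2-yl)-2-(methoxymethoxy)-3,4,5-trimethoxybenzene | CCOC(OCC)C(=C)c1cc(OC)c(OC)c(OC)c1OCOC | intermediate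
7 | 2-[2-(methoxymethoxy)-3,4,5-trimethoxyphenyl]prop-2-enal | COCOc1c(C(=C)C=O)cc(OC)c(OC)c1OC | intermediate
8 | 3,4-dimethoxyphenol | COc1ccc(O)cc1OC | starting material
9 | (2S)-3-(2-hydroxy-4,5-dimethoxyphenyl)-2-[2-(methoxymethoxy)-3,4,5-trimethoxyphenyl]propanal (not isolated) | COCOc1c([C@@H](C=O)Cc2cc(OC)c(OC)cc2O)cc(OC)c(OC)c1OC | intermediate
10 | (3S)-6,7-dimethoxy-3-[2-(methoxymethoxy)-3,4,5-trimethoxyphenyl]chroman-2-ol (C2 anomers) | COCOc1c([C@@H]2Cc3cc(OC)c(OC)cc3OC2O)cc(OC)c(OC)c1OC | intermediate
11 | (2S)-3-(2-hydroxy-4,5-dimethoxyphenyl)-2-[2-(methoxymethoxy)-3,4,5-trimethoxyphenyl]propan-1-ol | COCOc1c([C@@H](CO)Cc2cc(OC)c(OC)cc2O)cc(OC)c(OC)c1OC | intermediate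
12 | (3S)-6,7-dimethoxy-3-[2-(methoxymethoxy)-3,4,5-trimethoxyphenyl]chroman | COCOc1c([C@H]2COc3cc(OC)c(OC)cc3C2)cc(OC)c(OC)c1OC | intermediate
13 | 6-[(3S)-6,7-dimethoxychroman-3-yl]-2,3,4-trimethoxyphenol | COc1cc([C@H]2COc3cc(OC)c(OC)cc3C2)c(O)c(OC)c1OC | intermediate
14 | 5-[(3S)-6,7-dimethoxy-3,4-dihydro-2H-chromen-3-yl]-2,3-dimethoxycyclohexa-2,5-diene-1,4-dione | COC1=C(OC)C(=O)C([C@H]2COc3cc(OC)c(OC)cc3C2)=CC1=O | target

**Step count and risks**

Total: 8 steps. Longest linear sequence: 8 steps (1 to 14); 3 enters at step 2 and 8 at step 4.

Step 4 (key step). The most likely failure is poor facial selectivity in the protonation of the conjugated, weakly basic α-aryl enamine, with the phenol substrate acting as a competing achiral proton source. Sluggish C-alkylation by the hindered α-aryl iminium ion, letting the acrolein oligomerise, is the second concern. The fallback is an auxiliary-controlled alkylation that sets out from 2 and comes back to the route at 12. Lithiation of 2 as in step 2 and opening of ethylene oxide (THF, −78 °C to rt) would give 2-[2-(methoxymethoxy)-3,4,5-trimethoxyphenyl]ethanol F1, which TEMPO/PhI(OAc)2 in MeCN/H2O would oxidise to [2-(methoxymethoxy)-3,4,5-trimethoxyphenyl]acetic acid F2. Activation with pivaloyl chloride/Et3N and acylation of lithiated (S)-4-benzyloxazolidin-2-one would give the N-acyl oxazolidinone F3. Evans alkylation of its sodium Z-enolate (NaN(SiMe3)2, THF, −78 °C) with commercial 2-bromo-4,5-dimethoxybenzyl bromide, on the face away from the benzyl group, would give the (2S)-alkylated imide F4, and LiBH4 would cleave the auxiliary to the (2S)-bromo alcohol F5. Intramolecular Buchwald–Hartwig-type C–O coupling (Pd(OAc)2, 2-(di-tert-butylphosphino)-1,1′-binaphthyl, Cs2CO3, toluene, 80 °C) would then close ring C to 12.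

Step 2. Metalation may occur in part next to the C4 methoxy group instead of the acetal oxygen, and the alkenylpalladium intermediate carrying an allylic acetal may couple slowly or lose ethoxide. The fallback fixes the regiochemistry by a sigmatropic shift; it sets out from 1 and comes back to the route at 7. O-Allylation (allyl bromide, K2CO3, acetone) would give 1-(allyloxy)-2,3,4-trimethoxybenzene F6, and Claisen rearrangement (N,N-diethylaniline, 200 °C), which can only reach the one free ortho carbon, would give 6-allyl-2,3,4-trimethoxyphenol F7. Methoxymethylation as in step 1 would give 1-allyl-2-(methoxymethoxy)-3,4,5-trimethoxybenzene F8, and Lemieux–Johnson cleavage (OsO4 cat., NaIO4, 2,6-lutidine, dioxane/H2O) would give [2-(methoxymethoxy)-3,4,5-trimethoxyphenyl]acetaldehyde F9. α-Methylenation (aqueous formaldehyde, pyrrolidine/propionic acid, i-PrOH, 45 °C) would then give 7.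

Step 3. The freed 2-arylacrolein may dimerise or oligomerise on concentration, and the aryl methoxymethyl ether may be partly lost in the acid. The fallback reaches the acrolein under neutral conditions; it sets out from 2 and comes back to the route at 7. Lithiation of 2, quenching with B(OiPr)3 and mild aqueous work-up would give [2-(methoxymethoxy)-3,4,5-trimethoxyphenyl]boronic acid F10. Suzuki–Miyaura coupling with commercial 2-bromoprop-2-en-1-ol (PdCl2(dppf), K2CO3, dioxane/H2O) would give 2-[2-(methoxymethoxy)-3,4,5-trimethoxyphenyl]prop-2-en-1-ol F11, and MnO2 in CH2Cl2 would oxidise the allylic alcohol to 7, used as the filtered solution.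

Step 8. Water may attack the ortho methoxy-bearing carbon C3′ instead of C5′, leading to ortho-quinone products, or the product quinone may be oxidised further in the aqueous medium. The fallback separates oxidation from hydrolysis; it sets out from 13 and comes back to the route at 14. PhI(OAc)2 in dry MeOH at 0 °C would trap the para position as the quinone monoketal 6-[(3S)-6,7-dimethoxychroman-3-yl]-2,3,4,4-tetramethoxycyclohexa-2,5-dien-1-one F12, which can be purified, and dilute aqueous oxalic acid in THF would then hydrolyse the ketal to 14.

**Further compounds**

F1 | step 4 | 2-[2-(methoxymethoxy)-3,4,5-trimethoxyphenyl]ethanol | COCOc1c(CCO)cc(OC)c(OC)c1OC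
F2 | step 4 | [2-(methoxymethoxy)-3,4,5-trimethoxyphenyl]acetic acid | COCOc1c(CC(=O)O)cc(OC)c(OC)c1OC
F3 | step 4 | (4S)-4-benzyl-3-{[2-(methoxymethoxy)-3,4,5-trimethoxyphenyl]acetyl}-1,3-oxazolidin-2-one | COCOc1c(CC(=O)N2C(=O)OC[C@@H]2Cc2ccccc2)cc(OC)c(OC)c1OC
F4 | step 4 | (4S)-4-benzyl-3-{(2S)-3-(2-bromo-4,5-dimethoxyphenyl)-2-[2-(methoxymethoxy)-3,4,5-trimethoxyphenyl]propanoyl}-1,3-oxazolidin-2-one | COCOc1c([C@H](Cc2cc(OC)c(OC)cc2Br)C(=O)N2C(=O)OC[C@@H]2Cc2ccccc2)cc(OC)c(OC)c1OC
F5 | step 4 | (2S)-3-(2-bromo-4,5-dimethoxyphenyl)-2-[2-(methoxymethoxy)-3,4,5-trimethoxyphenyl]propan-1-ol | COCOc1c([C@@H](CO)Cc2cc(OC)c(OC)cc2Br)cc(OC)c(OC)c1OC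
F6 | step 2 | 1-(allyloxy)-2,3,4-trimethoxybenzene | C=CCOc1ccc(OC)c(OC)c1OC
F7 | step 2 | 6-allyl-2,3,4-trimethoxyphenol | C=CCc1cc(OC)c(OC)c(OC)c1O
F8 | step 2 | 1-allyl-2-(methoxymethoxy)-3,4,5-trimethoxybenzene | C=CCc1cc(OC)c(OC)c(OC)c1OCOC
F9 | step 2 | [2-(methoxymethoxy)-3,4,5-trimethoxyphenyl]acetaldehyde | COCOc1c(CC=O)cc(OC)c(OC)c1OC
F10 | step 3 | [2-(methoxymethoxy)-3,4,5-trimethoxyphenyl]boronic acid | COCOc1c(B(O)O)cc(OC)c(OC)c1OC
F11 | step 3 | 2-[2-(methoxymethoxy)-3,4,5-trimethoxyphenyl]prop-2-en-1-ol | COCOc1c(C(=C)CO)cc(OC)c(OC)c1OC
F12 | step 8 | 6-[(3S)-6,7-dimethoxychroman-3-yl]-2,3,4,4-tetramethoxycyclohexa-2,5-dien-1-one | COC1=C(OC)C(OC)(OC)C=C([C@H]2COc3cc(OC)c(OC)cc3C2)C1=O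
A1 | alternative 1 | (2,3,4,5-tetramethoxyphenyl)lithium | [Li]c1cc(OC)c(OC)c(OC)c1OC
A2 | alternative 1 | 4,4,5,5-tetramethyl-2-vinyl-1,3,2-dioxaborolane (pinacol vinylboronate) | C=CB1OC(C)(C)C(C)(C)O1
A3 | alternative 1 | 2-(benzyloxy)-4,5-dimethoxyphenyl trifluoromethanesulfonate | COc1cc(OCc2ccccc2)c(OS(=O)(=O)C(F)(F)F)cc1OC
A4 | alternative 1 | pinacol [(1S)-2-(2-benzyloxy-4,5-dimethoxyphenyl)-1-(2,3,4,5-tetramethoxyphenyl)ethyl]boronate | COc1cc([C@H](Cc2cc(OC)c(OC)cc2OCc2ccccc2)B2OC(C)(C)C(C)(C)O2)c(OC)c(OC)c1OC
A5 | alternative 2 | 6,7-dimethoxy-2H-chromene | COc1cc2OCC=Cc2cc1OC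
A6 | alternative 2 | 2,3-dimethoxy-1,4-benzoquinone | COC1=C(OC)C(=O)C=CC1=O
A7 | alternative 2 | (6aS,11aS)-8-hydroxy-2,3,9,10-tetramethoxypterocarpan (cis ring fusion) | COc1cc2OC[C@@H]3c4cc(O)c(OC)c(OC)c4O[C@@H]3c2cc1OC
A8 | alternative 2 | (3S)-3-(2,5-dihydroxy-3,4-dimethoxyphenyl)-6,7-dimethoxychroman | COc1cc2OC[C@@H](Cc2cc1OC)c1cc(O)c(OC)c(OC)c1O
A9 | alternative 3 | 1-[(2S)-1-(ethynyloxy)pent-4-yn-2-yl]-2,3,4,5-tetramethoxybenzene | C#CC[C@H](COC#C)c1cc(OC)c(OC)c(OC)c1OC
A10 | alternative 3 | bis(pinacolboryl)acetylene | CC1(C)OB(C#CB2OC(C)(C)C(C)(C)O2)OC1(C)C
A11 | alternative 3 | (3S)-6,7-bis(pinacolboryl)-3-(2,3,4,5-tetramethoxyphenyl)chroman | COc1cc([C@H]2COc3cc(B4OC(C)(C)C(C)(C)O4)c(B4OC(C)(C)C(C)(C)O4)cc3C2)c(OC)c(OC)c1OC
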